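Ring C (O1, C2, C3, C4, C4a, C8a) is disconnected at O1–C2 and C4–C4a. Ring A becomes a phenol acting as 1,3-O,C-dinucleophile, and C2–C3–C4 becomes an enantiopure (R)-4-aryl-beta-lactone acting as 1,3-dielectrophile. In one flask the aryloxide opens the lactone at its benzylic carbon with inversion (O1–C2, C2 set as S). The released carboxylate is then activated to acylate the ortho carbon (C4–C4a). The step exploits the latent symmetry of ring A: with O5 and O7 both methylated, the C6 prenyl group lies para to O1 and C4a and C8 are equivalent, so no regiochemical choice exists. The precursors are 3,5-dimethoxy-4-prenylphenol and the lactone; chelation-controlled 5-O-demethylation finishes.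

Key step: step 5

Remark: flavanone numbering (O1, C2, C3, C4, C4a, C5 to C8, C8a, primed numbers for ring B) is used for all compounds that hold ring C or its atoms.

Step 1
Reactants: 1 1,3-dimethoxybenzene; 2 prenyl bromide (1-bromo-3-methylbut-2-ene)
Product: 4 1,3-dimethoxy-2-(3-methylbut-2-en-1-yl)benzene, via 2,6-dimethoxyphenyllithium 3 (not isolated)
Conditions: n-BuLi, THF, 0 °C to rt; CuBr·SMe2 (10 mol%), 2, −78 °C to rt
Reagents that add atoms: none
Why: Directed ortho-metalation takes place at C2 between the two cooperating methoxy groups, and the copper-assisted SN2 allylation of aryllithium 3 with the primary allylic bromide 2 should deliver the linear prenyl arene.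

Step 2
Reactants: 4 1,3-dimethoxy-2-(3-methylbut-2-en-1-yl)benzene
Product: 6 3,5-dimethoxy-4-(3-methylbut-2-en-1-yl)phenol, via aryl pinacol boronate 5 (not isolated)
Conditions: [Ir(OMe)(cod)]2 (1.5 mol%), 4,4'-di-tert-butyl-2,2'-bipyridine (3 mol%), B2pin2 (1.0 equiv), THF, 80 °C; then aq. H2O2, NaOH, THF, 0 °C
Reagents that add atoms: hydrogen peroxide OO
Why: Sterically governed iridium-catalysed C–H borylation (Hartwig–Miyaura type) can reach only C5 of 4, the one ring C–H without an ortho substituent, the trisubstituted alkene being a poor partner for hydroboration, and the boronate is then oxidised at the same carbon by 1,2-aryl migration from boron to oxygen.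

Step 3
Reactants: 7 ethyl 3-oxo-3-(3,4,5-trimethoxyphenyl)propanoate
Product: 9 (R)-3-hydroxy-3-(3,4,5-trimethoxyphenyl)propanoic acid, via ethyl (R)-hydroxy ester 8 (not isolated)
Conditions: RuCl2[(S)-BINAP] (0.5 mol%), H2 (10 bar), EtOH, 60 °C; then LiOH, THF/H2O, 0 °C to rt; 1 M HCl to pH 3
Reagents that add atoms: lithium hydroxide [Li+].[OH-]
Why: Noyori asymmetric hydrogenation of the beta-keto ester through its ruthenium chelate sets the carbinol centre, (S)-BINAP giving the (R)-alcohol (same spatial sense as for alkyl beta-keto esters, the descriptor changing because aryl outranks CH2CO2Et), and mild saponification leaves this centre untouched while recrystallisation of 9 can raise its enantiomeric purity.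

Step 4
Reactants: 9 (R)-3-hydroxy-3-(3,4,5-trimethoxyphenyl)propanoic acid
Product: 11 (R)-4-(3,4,5-trimethoxyphenyl)oxetan-2-one, via carboxylic sulfonic mixed anhydride 10 (not isolated)
Conditions: PhSO2Cl (2 equiv), pyridine, 0 to 4 °C; cold work-up, product stored cold
Reagents that add atoms: none
Why: Carboxyl-group activation as mixed anhydride 10 followed by 4-exo-trig attack of the free hydroxyl on the acyl carbon (beta-lactonisation of a beta-hydroxy acid with a sulfonyl chloride in pyridine) leaves the C–O bond at the stereocentre intact, so that the (R) configuration is retained.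

Step 5
Reactants: 6 3,5-dimethoxy-4-(3-methylbut-2-en-1-yl)phenol; 11 (R)-4-(3,4,5-trimethoxyphenyl)oxetan-2-one
Product: 15 (S)-5,7-dimethoxy-6-(3-methylbut-2-en-1-yl)-2-(3,4,5-trimethoxyphenyl)chroman-4-one, via sodium aryloxide 12 (not isolated), via sodium (S)-3-aryloxycarboxylate 13 (not isolated), via mixed trifluoroacetic anhydride 14 (not isolated)
Conditions: 6, NaH (1.0 equiv), 15-crown-5, THF, 0 °C; 11 added slowly, 0 °C to rt; then CH2Cl2, 2,6-di-tert-butyl-4-methylpyridine, (CF3CO)2O, 0 °C to rt
Reagents that add atoms: none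
Why: Proposed new method: aryloxide 12 attacks the strained lactone 11 at its benzylic C4 in an SN2 alkyl–oxygen cleavage, which forms O1–C2 and releases carboxylate 13, while attack at the acyl carbon only gives an aryl ester alkoxide that, in the absence of a proton source, re-closes to the lactone, so that the irreversible carboxylate-forming path should drain the mixture; (CF3CO)2O then converts 13 into mixed anhydride 14, whose acyl carbon is attacked by the ring carbon ortho to the new ether oxygen to form C4–C4a. The closest known reaction types are the inverting alkyl–oxygen opening of beta-propiolactone and 4-alkyl-beta-lactones by aryloxide, azide and sulfonamide anions and the (CF3CO)2O-mediated intramolecular Friedel–Crafts acylation of 3-aryloxypropanoic acids to chroman-4-ones; not yet shown are the pairing of a 4-aryl-beta-lactone with an electron-rich aryloxide and the coupling of both events in one flask. Ring C closes by a 6-exo-trig attack of the arene on the exocyclic C=O of 14, followed by loss of trifluoroacetate and of the ring proton. The only stereocentre, C2, is controlled by the substrate: backside displacement turns (R)-11 into the (S)-ether, and the acylation does not touch this carbon. The step needs O- over C-alkylation, alkyl over acyl attack and a single site of acylation: the site question is removed by the symmetry of 6 (one OH, two equivalent ortho C–H, para position blocked by the prenyl group), which also excludes the 8-prenyl isomer, the crown-ether-separated ion pair in THF favours O-alkylation, and slow addition of 11 to fully deprotonated 6 keeps chain growth through 13 and trapping of the acyl adduct low. The hindered pyridine takes up the CF3CO2H set free so that the prenyl double bond and the benzylic ether are not protonated.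

Step 6
Reactants: 15 (S)-5,7-dimethoxy-6-(3-methylbut-2-en-1-yl)-2-(3,4,5-trimethoxyphenyl)chroman-4-one
Product: 17 artoflavanone = (S)-5-hydroxy-7-methoxy-6-(3-methylbut-2-en-1-yl)-2-(3,4,5-trimethoxyphenyl)chroman-4-one, via dichloroboron chelate 16 (not isolated)
Conditions: BCl3 (1.1 equiv), CH2Cl2, −78 to −20 °C; cold aq. NaHCO3
Reagents that add atoms: none
Why: Chelation-controlled Lewis-acid ether cleavage: BCl3 binds the C4 carbonyl oxygen and the peri 5-methoxy oxygen in a six-membered chelate so that chloride removes only this methyl group, while one equivalent of reagent, low temperature and the absence of strong base should spare the 7-, 3'-, 4'- and 5'-methoxy groups, the prenyl double bond and the configuration at C2.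

Compound list
1 | 1,3-dimethoxybenzene | COc1cccc(OC)c1 | starting material
2 | prenyl bromide (1-bromo-3-methylbut-2-ene) | CC(C)=CCBr | starting material
3 | 2,6-dimethoxyphenyllithium | [Li]c1c(OC)cccc1OC | intermediate
4 | 1,3-dimethoxy-2-(3-methylbut-2-en-1-yl)benzene | COc1cccc(OC)c1CC=C(C)C | intermediate
5 | 2-[3,5-dimethoxy-4-(3-methylbut-2-en-1-yl)phenyl]-4,4,5,5-tetramethyl-1,3,2-dioxaborolane | COc1cc(B2OC(C)(C)C(C)(C)O2)cc(OC)c1CC=C(C)C | intermediate
6 | 3,5-dimethoxy-4-(3-methylbut-2-en-1-yl)phenol | COc1cc(O)cc(OC)c1CC=C(C)C | intermediate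
7 | ethyl 3-oxo-3-(3,4,5-trimethoxyphenyl)propanoate | CCOC(=O)CC(=O)c1cc(OC)c(OC)c(OC)c1 | starting material
8 | ethyl (R)-3-hydroxy-3-(3,4,5-trimethoxyphenyl)propanoate | CCOC(=O)C[C@@H](O)c1cc(OC)c(OC)c(OC)c1 | intermediate
9 | (R)-3-hydroxy-3-(3,4,5-trimethoxyphenyl)propanoic acid | OC(=O)C[C@@H](O)c1cc(OC)c(OC)c(OC)c1 | intermediate
10 | (R)-3-hydroxy-3-(3,4,5-trimethoxyphenyl)propanoic benzenesulfonic anhydride | O=C(C[C@@H](O)c1cc(OC)c(OC)c(OC)c1)OS(=O)(=O)c1ccccc1 | intermediate
11 | (R)-4-(3,4,5-trimethoxyphenyl)oxetan-2-one | O=C1C[C@H](c2cc(OC)c(OC)c(OC)c2)O1 | intermediate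
12 | sodium 3,5-dimethoxy-4-(3-methylbut-2-en-1-yl)phenoxide | [Na+].[O-]c1cc(OC)c(CC=C(C)C)c(OC)c1 | intermediate
13 | sodium (S)-3-[3,5-dimethoxy-4-(3-methylbut-2-en-1-yl)phenoxy]-3-(3,4,5-trimethoxyphenyl)propanoate | [Na+].[O-]C(=O)C[C@H](Oc1cc(OC)c(CC=C(C)C)c(OC)c1)c1cc(OC)c(OC)c(OC)c1 | intermediate
14 | (S)-3-[3,5-dimethoxy-4-(3-methylbut-2-en-1-yl)phenoxy]-3-(3,4,5-trimethoxyphenyl)propanoic trifluoroacetic anhydride | O=C(C[C@H](Oc1cc(OC)c(CC=C(C)C)c(OC)c1)c1cc(OC)c(OC)c(OC)c1)OC(=O)C(F)(F)F | intermediate
15 | (S)-5,7-dimethoxy-6-(3-methylbut-2-en-1-yl)-2-(3,4,5-trimethoxyphenyl)chroman-4-one | COc1cc2c(c(OC)c1CC=C(C)C)C(=O)C[C@@H](c1cc(OC)c(OC)c(OC)c1)O2 | intermediate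
16 | (S)-5-(dichloroboryloxy)-7-methoxy-6-(3-methylbut-2-en-1-yl)-2-(3,4,5-trimethoxyphenyl)chroman-4-one (boron chelated by the C4 carbonyl oxygen) | COc1cc2c(c(OB(Cl)Cl)c1CC=C(C)C)C(=O)C[C@@H](c1cc(OC)c(OC)c(OC)c1)O2 | intermediate
17 | artoflavanone, (S)-5-hydroxy-7-methoxy-6-(3-methylbut-2-en-1-yl)-2-(3,4,5-trimethoxyphenyl)chroman-4-one | COc1cc2c(c(O)c1CC=C(C)C)C(=O)C[C@@H](c1cc(OC)c(OC)c(OC)c1)O2 | target

Total step count: 6
Longest linear sequence: 4 steps (1, 2, 5, 6 or 3, 4, 5, 6)

Steps most likely to fail

Step 5. Several processes may compete with the benzylic SN2 opening: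
- attack of the aryloxide at the acyl carbon;
- deprotonation at C3 followed by beta-elimination;
- C-alkylation of the ambident aryloxide;
- chain growth by attack of the product carboxylate on further lactone.

Partial ionisation at the benzylic carbon would erode the enantiomeric purity, and acid released in the acylation stage may damage the prenyl chain. The fallback uses known chemistry. It sets out from hydroxy ester 8, isolated by leaving out the saponification in step 3, and from phenol 6.
- A Mitsunobu reaction (PPh3, DIAD, toluene, 0 °C) forms the aryl ether with inversion and should give ethyl (S)-3-[3,5-dimethoxy-4-(3-methylbut-2-en-1-yl)phenoxy]-3-(3,4,5-trimethoxyphenyl)propanoate F1.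
- LiOH in THF/H2O should give (S)-3-[3,5-dimethoxy-4-(3-methylbut-2-en-1-yl)phenoxy]-3-(3,4,5-trimethoxyphenyl)propanoic acid F2.
- (CF3CO)2O with the hindered pyridine in CH2Cl2 at 0 °C carries F2 through 14 in an intramolecular Friedel–Crafts acylation.

The route is rejoined at 15. The lactone and step 4 are then not needed, and the two ring bonds are made in separate flasks.

Step 6. Three processes may spoil the last step: over-demethylation at the hindered 4'-methoxy group, hydrochlorination of the prenyl chain or its cyclisation onto the freed 5-hydroxyl, and Lewis-acid-induced opening of ring C with loss of configurational purity. The fallback introduces the prenyl group last, so that it never meets the Lewis acid. It sets out from lactone 11.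
- Purchased 3,5-dimethoxyphenol is deprotonated with NaH to sodium 3,5-dimethoxyphenoxide F3.
- Under the conditions of step 5 this passes through sodium (S)-3-(3,5-dimethoxyphenoxy)-3-(3,4,5-trimethoxyphenyl)propanoate F4 and (S)-3-(3,5-dimethoxyphenoxy)-3-(3,4,5-trimethoxyphenyl)propanoic trifluoroacetic anhydride F5 to (S)-5,7-dimethoxy-2-(3,4,5-trimethoxyphenyl)chroman-4-one F6.
- BCl3 cleaves the 5-methyl ether by way of (S)-5-(dichloroboryloxy)-7-methoxy-2-(3,4,5-trimethoxyphenyl)chroman-4-one F7 to (S)-5-hydroxy-7-methoxy-2-(3,4,5-trimethoxyphenyl)chroman-4-one F8.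
- A Tsuji–Trost O-allylation with tert-butyl 2-methylbut-3-en-2-yl carbonate and Pd(PPh3)4 (THF, 0 °C) should give (S)-7-methoxy-5-(2-methylbut-3-en-2-yloxy)-2-(3,4,5-trimethoxyphenyl)chroman-4-one F9.
- An aromatic Claisen rearrangement (Eu(fod)3 cat., toluene, 80 °C) moves the chain with allyl inversion to C6, the only free ortho position.

The route is rejoined at 17.

Step 2. Hydroboration or isomerisation of the prenyl double bond by iridium boryl and hydride species may occur. C–H activation of the electron-rich arene may be sluggish, and the electron-rich phenol may be over-oxidised. The fallback installs the prenyl group on a ring that already carries the oxygen. It sets out from prenyl bromide 2.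
- Purchased 3,5-dimethoxyphenol is silylated (TIPSCl, imidazole, DMF) to (3,5-dimethoxyphenoxy)triisopropylsilane F10.
- n-BuLi (THF, 0 °C to rt) lithiates between the two methoxy groups, the bulky silyl ether being no directing group, to 2,6-dimethoxy-4-(triisopropylsilyloxy)phenyllithium F11.
- CuBr·SMe2 and 2 should give [3,5-dimethoxy-4-(3-methylbut-2-en-1-yl)phenoxy]triisopropylsilane F12.
- TBAF in THF removes the silyl group.

The route is rejoined at 6.

Further compounds
F1 | step 5 | ethyl (S)-3-[3,5-dimethoxy-4-(3-methylbut-2-en-1-yl)phenoxy]-3-(3,4,5-trimethoxyphenyl)propanoate | CCOC(=O)C[C@H](Oc1cc(OC)c(CC=C(C)C)c(OC)c1)c1cc(OC)c(OC)c(OC)c1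
F2 | step 5 | (S)-3-[3,5-dimethoxy-4-(3-methylbut-2-en-1-yl)phenoxy]-3-(3,4,5-trimethoxyphenyl)propanoic acid | OC(=O)C[C@H](Oc1cc(OC)c(CC=C(C)C)c(OC)c1)c1cc(OC)c(OC)c(OC)c1
F3 | step 6 | sodium 3,5-dimethoxyphenoxide | [Na+].[O-]c1cc(OC)cc(OC)c1
F4 | step 6 | sodium (S)-3-(3,5-dimethoxyphenoxy)-3-(3,4,5-trimethoxyphenyl)propanoate | [Na+].[O-]C(=O)C[C@H](Oc1cc(OC)cc(OC)c1)c1cc(OC)c(OC)c(OC)c1
F5 | step 6 | (S)-3-(3,5-dimethoxyphenoxy)-3-(3,4,5-trimethoxyphenyl)propanoic trifluoroacetic anhydride | O=C(C[C@H](Oc1cc(OC)cc(OC)c1)c1cc(OC)c(OC)c(OC)c1)OC(=O)C(F)(F)F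
F6 | step 6 | (S)-5,7-dimethoxy-2-(3,4,5-trimethoxyphenyl)chroman-4-one | COc1cc2c(c(OC)c1)C(=O)C[C@@H](c1cc(OC)c(OC)c(OC)c1)O2
F7 | step 6 | (S)-5-(dichloroboryloxy)-7-methoxy-2-(3,4,5-trimethoxyphenyl)chroman-4-one | COc1cc2c(c(OB(Cl)Cl)c1)C(=O)C[C@@H](c1cc(OC)c(OC)c(OC)c1)O2
F8 | step 6 | (S)-5-hydroxy-7-methoxy-2-(3,4,5-trimethoxyphenyl)chroman-4-one | COc1cc2c(c(O)c1)C(=O)C[C@@H](c1cc(OC)c(OC)c(OC)c1)O2
F9 | step 6 | (S)-7-methoxy-5-(2-methylbut-3-en-2-yloxy)-2-(3,4,5-trimethoxyphenyl)chroman-4-one | COc1cc2c(c(OC(C)(C)C=C)c1)C(=O)C[C@@H](c1cc(OC)c(OC)c(OC)c1)O2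
F10 | step 2 | (3,5-dimethoxyphenoxy)triisopropylsilane | COc1cc(O[Si](C(C)C)(C(C)C)C(C)C)cc(OC)c1
F11 | step 2 | 2,6-dimethoxy-4-(triisopropylsilyloxy)phenyllithium | [Li]c1c(OC)cc(O[Si](C(C)C)(C(C)C)C(C)C)cc1OC
F12 | step 2 | [3,5-dimethoxy-4-(3-methylbut-2-en-1-yl)phenoxy]triisopropylsilane | COc1cc(O[Si](C(C)C)(C(C)C)C(C)C)cc(OC)c1CC=C(C)C
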